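The numbers in the tables are simulated on assumed constants; noise was put on by code.

Per cent of the substrate charged is the unit in which the meeting about this flask laid the ochre and teal runs side by side, since it puts different charges on one scale.

| flask | substrate | reagent in the second phase | remark | time | volume of the second phase over the first |
|---|---|---|---|---|---|
| ochre | 0.10 M | 0.60 M | run made earlier |  |  |
| teal | 0.15 M | 0.60 M | run made earlier |  |  |
| flask | 0.20 M | 0.600 M |  | 20 min | 1.0 |

| run | time / min | target / % | substrate / % |
|---|---|---|---|
| ochre | 5.00 | 23.4 | 66.2 |
| ochre | 10.0 | 20.5 | 56.7 |
| ochre | 15.0 | 17.8 | 48.4 |
| ochre | 20.0 | 13.7 | 41.6 |
| ochre | 25.0 | 12.3 | 36.8 |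
| teal | 5.00 | 22.2 | 64.8 |
| teal | 10.0 | 18.5 | 55.7 |
| teal | 15.0 | 16.0 | 48.3 |
| teal | 20.0 | 13.5 | 42.9 |
| teal | 25.0 | 12.8 | 37.2 |

(each reading ± 0.5 percentage points)

- in percentages every species weighs as the substrate in it: one homo dimer counts as two
- in the second phase: reagent in the second phase; everything else is in the first
- charges count per volume of the first phase; a concentration in a rate is the amount of a species over the volume of its own phase; every rate counts per litre of the first phase
- the earlier runs were read with a standard deviation of 0.5 percentage points
- what may be going on: reagent in the reaction phase <-> reagent in the second phase; substrate + reagent in the reaction phase <-> target; reagent in the reaction phase + target -> over-reacted product; 2 substrate -> homo dimer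
- the earlier runs hold the two phases in the same ratio of volumes as the flask asked about

- north-west: doubling the transfer coefficient of the reagent in the second phase, all else as stated
- west: doubling the amount of reagent in the second phase, all else as stated

* how much target there is at 20 min, in percent of the substrate charged
* the change that raises the amount of target at 20 min, in percent of the substrate charged most ("none" if none brings more than 2 percentage points) (north-west / west / none)
* amount of target at 20 min, in percent of the substrate charged, after west

The first speaker reported that at 20.0 min target over substrate read 0.329 in the ochre run and 0.315 in the teal run, and proposed to carry their mean, the holding ratio, meaning target over free substrate at one moment, 0.322, which she read as the mark of a pre-equilibrium, a pair running both ways so that target follows substrate as a fast state follows a slow one. Taking substrate from the same two readings, 42.2%, she reckoned as her own figure 13.6% of target for the flask.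

The forecast, made by a colleague, stood lower at 13%, a figure reached by stepping through the charge of the flask with a ratio that falls as the reagent is used and a drain through over-reaction, and it gave 6.8% after west and none as the best change, in its words “Doubling reagent speeds over-reaction” while faster transfer changes little.

The flask gave 12.6% of target and 9.78% after west, and the best change came out as none, with north-west moving target by −0.19 percentage points and west by −2.8 points.

    reagent in the reaction phase ⇌ reagent in the second phase, rate k1*([reagent in the reaction phase] - [reagent in the second phase]/K1) per volume of the first phase (partition coefficient = 0.450, kL = 0.00410 s⁻¹)
    substrate + reagent in the reaction phase ⇌ target (K = 1.00 M⁻¹, k = 0.0220 M⁻¹ s⁻¹)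
    reagent in the reaction phase + target → over-reacted product (k = 0.00420 M⁻¹ s⁻¹)
    2 substrate → homo dimer (k = 0.00110 M⁻¹ s⁻¹)

With 41% of substrate left in the flask, the holding ratio gives 13.2% of target. The flask keeps its target tied to substrate because target returns, the backward turnover being 92% of the forward one, and the run without that return reaches 36.3% against 12.6%, a strong effect but not the whole account. For the neighbour flask charged with 0.80 M of substrate, scaling the ratio by c(reagent in the reaction phase), 0.230 M against 0.318 M, and applying it to 28.5% of substrate gives 6.63%. The computed neighbour holds 6.49%.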